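**The leftover.** I began with what stayed out of the chains in two earlier closed flasks of free monomer, protic impurity and initiator: the last readings left 0.0314 M in elm and 0.0334 M in ash, although ash had been charged with twice the free monomer.

the same everywhere: initiator 3.6 mM
- elm: free monomer 0.063 M; protic impurity 0.020 M; run made earlier
- ash: free monomer 0.13 M; protic impurity 0.020 M; run made earlier
- spring: free monomer 0.10 M; protic impurity 0.0200 M; time 30 h
- noon: free monomer 0.15 M; protic impurity 0.0200 M; time 30 h

| run | time / h | monomer in chains / % |
|---|---|---|
| elm | 4.00 | 37.3 |
| elm | 8.00 | 46.0 |
| elm | 12.0 | 50.2 |
| elm | 15.0 | 50.7 |
| elm | 20.0 | 50.1 |
| ash | 4.00 | 46.1 |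
| ash | 8.00 | 64.1 |
| ash | 12.0 | 72.3 |
| ash | 15.0 | 73.7 |
| ash | 20.0 | 74.3 |

(readings scatter by 1 percentage point)

1. which of the two ends with the longer chains by the average number of monomer units in a chain (chains begun, living or dead) ("neither" if they lie within 10 %) (spring / noon / neither)
2. average number of monomer units in a chain (chains begun, living or dead) at the end, spring
3. average number of monomer units in a chain (chains begun, living or dead) at the end, noon

- the average divides the monomer in chains by the number of chains begun, living and dead together
- the earlier runs were read with a standard deviation of 1 percentage point
- the earlier runs do not show the number of chains; that part of a forecast is a guess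

**Turning time.** By hand, a longer wait mattered while the readings climbed, but elm read 50.7 % at 15.0 h and 50.1 % at 20.0 h, and ash read 73.7 % and 74.3 %, so I took 30 h as plateau for spring and noon.

**Turning charge.** By hand, a fixed share staying out would have grown with the charge and a fixed amount would not, and the two runs looked like the second case. So I carried the leftover, the free monomer charged minus the monomer in chains on the plateau, at 0.0324 M as the mean of both runs, holding protic impurity and initiator at the charges those runs shared. Elm and ash were my two ends, joined by a line of slope one for monomer in chains against free monomer charged; noon, charged with more free monomer than ash, lay beyond that line's end.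

**Turning initiator.** By hand, more initiator meant more chains at the same monomer, but the readings did not show the number of chains, so I guessed one chain per initiator charged. My estimate of the average, the number-average degree of polymerisation, was then c(free monomer) minus the leftover, over c(initiator): 18.8 for spring and 32.7 for noon, so I expected noon to end longer.

**The forecast.** The forecast gave noon, with 9 for spring and 15 for noon, on the words “The runs do not fix this; I guess about 8 mM”, a chain count different from mine.

**The result.** The flasks gave noon, with 19.8 for spring and 34.1 for noon.

    free monomer + initiator → living end + monomer in chains (k = 1.10 M⁻¹ min⁻¹)
    free monomer + living end → monomer in chains + living end, rate k2*[living end]*[free monomer] (k = 1.10 M⁻¹ min⁻¹)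
    monomer in chains + living end → free monomer + living end, rate k3*[living end] as long as [monomer in chains] is above zero (k = 0.0120 min⁻¹)
    protic impurity + free monomer → quenched substrate (k = 0.250 M⁻¹ min⁻¹)
    free monomer + initiator → spent initiator (k = 0.0350 M⁻¹ min⁻¹)

**The neighbour.** At the end the leftover stood at 0.0311 M in spring and 0.0311 M in noon, against my 0.0324 M, and the living end stood at 0.00349 M in noon, against my 3.6 mM. A further flask like noon, charged with 0.037 M of free monomer, came out by the same reckoning at 1.28 units per chain. Its leftover stood at 0.0307 M, and its average was 1.80.

The readings were generated by integration for substances that don't exist, noise included.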